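Readings and results come from a simulation for substances that don't exist; the scatter is artificial.

The north run, charged with 0.034 M of substrate and 0.050 M of reagent, shows product at 23.9% after 0.833 min and 24.0% after 10.0 min, and the other two runs stand as level.

| setting | north | west | north-west | flask |
|---|---|---|---|---|
| substrate | 0.034 M | 0.075 M | 0.050 M | 0.050 M |
| reagent | 0.050 M | 0.050 M | 0.025 M | 0.0500 M |
| remark | run made earlier | run made earlier | run made earlier |  |
| time |  |  |  | 12 min |

| north: time / min | north: product / % | west: time / min | west: product / % | north-west: time / min | north-west: product / % |
|---|---|---|---|---|---|
| 0.833 | 23.9 | 1.33 | 15.0 | 0.833 | 15.4 |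
| 2.00 | 24.0 | 3.00 | 14.2 | 2.00 | 15.7 |
| 4.00 | 24.4 | 6.00 | 14.8 | 4.00 | 16.4 |
| 10.0 | 24.0 | 10.0 | 15.1 | 10.0 | 15.5 |

(scatter of a reading: 0.5 percentage points)

- which holds at 12 min: what has brought the reaction to rest, or that it has not come to rest (the reagent has run out first / it is still moving / all of the substrate has reacted / forward and back rates have come level)
- how much product there is at 12 min, in percent of the substrate charged

- amounts and yields of product count crystals too
- given per volume of solution although it is solid: crystals
- what may be going on: 2 reagent -> homo dimer; substrate <-> intermediate A; crystals <-> product; substrate + reagent -> intermediate B; reagent + intermediate A -> product; intermediate B <-> intermediate C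
- the reaction counts as stopped when no species that holds the substrate changes by six tenths of a point or more over the second half of the time

Two of us dispute what stopped these runs. My colleague holds that forward and back rates have come level. A balance, she says, keeps its percent at a given substrate charge, so she reads the flask off the north-west run, which shares its 0.050 M of substrate, and expects 15.8%.

I hold that the reagent ran out in each run, and so I count product as a concentration, not a percent. Averaged and multiplied by the charge, the plateau is 0.00819 M in the north run and 0.0111 M in the west run. It is higher in the west run by a factor of 1.36, while the substrate charge grew by a factor of 2.21.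

At this reagent charge, the plateau therefore climbs 0.00254 M for each doubling of substrate; this gain per doubling is what I carry. The flask lies 0.556 of a doubling above the north run, so I reckon 0.00960 M, or 19.2% of its substrate.

The forecast takes my side and interpolates likewise between the north and west runs: it says that the reagent has run out first, with 19% of product, between 17.5% and 20.5%, and calls the plateau “a sudden halt, not a balance”.

The flask gives 18.8% of product at 12 min, which is 0.00940 M against my 0.00960 M, and the reagent has run out first, with 0% of the reagent charge left.

    2 reagent → homo dimer (k = 4.30 /M/s)
    substrate ⇌ intermediate A (K = 0.730, k = 0.0230 /s)
    crystals ⇌ product, rate k3*(cs3 - [product]) while solid is left; crystals form when [product] > cs3 (solubility = 11.0 mM, k = 8.00 /s)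
    substrate + reagent → intermediate B (k = 0.720 /M/s)
    reagent + intermediate A → product (k = 22.0 /M/s)
    intermediate B ⇌ intermediate C (K = 0.370, k = 0.0450 /s)

My colleague's level rates do stand in the flask, between substrate and intermediate A: 39.9% and 29.1% give a ratio of 0.729, beside the constant 0.73. Carried to a neighbour charged with 0.12 M of substrate and the same reagent, the gain per doubling gives 0.0128 M, or 10.7% of its substrate, and that neighbour holds 10.0%.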